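The cyclohexane ring of the 7-oxabicyclo[4.1.0]heptane core is disconnected at C5–C6 and C3–C4. One Diels–Alder reaction joins a 1-alkoxy-2-silyloxy-3-methylbutadiene (C3, C2, C1 and C6, carrying both ester oxygens and the methyl group) with a chiral α'-hydroxy vinyl ketone (C4, C5 and the complete side chain). It exploits the cis C3–O/C4 relationship (endo rule) and the contiguous C1–C2–C3 oxygenation, which is the pattern of an oxygenated diene. The hydrogen-bonded side-chain carbinol controls the facial sense. The enol silane left at C1–C2 is then turned into the cis-epoxy alcohol, and the carbinol is inverted while it is acetylated.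

Key step: step 7

Remarks: Target numbering used throughout: C1 = methyl-bearing epoxide carbon, C2 and C3 = angelate-bearing carbons, C4 = carbon bearing the side chain, C5 = CH2, C6 = epoxide CH, O7 = epoxide oxygen. Assumption: in the double acylation of step 14 the C3 hydroxyl is taken to react first; either monoester leads to the same product.

Step 1
Reactants: 1 methyl (R)-glycidate; 2 (2-methylprop-1-en-1-yl)magnesium bromide
Product: 3 methyl (2R)-2-hydroxy-5-methylhex-4-enoate
Conditions: CuI (10 mol %), THF, −40 → −20 °C; aq NH4Cl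
Reagents that add atoms: none
Why: Copper-catalysed Grignard opening of the terminal epoxide at its CH2 carbon is faster than ester addition at low temperature and leaves the existing stereocentre untouched (retention).

Step 2
Reactants: 3 methyl (2R)-2-hydroxy-5-methylhex-4-enoate
Product: 4 (2R)-2-hydroxy-N-methoxy-N,5-dimethylhex-4-enamide
Conditions: MeNH(OMe)·HCl, iPrMgCl (4 equiv), THF, −20 → 0 °C
Reagents that add atoms: N,O-dimethylhydroxylamine hydrochloride, CNOC.Cl
Why: Weinreb amide formation by aminolysis of the ester with the magnesium amide made in the flask, which tolerates the free α-hydroxyl (as its alkoxide) and should not epimerise the carbinol centre.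

Step 3
Reactants: 4 (2R)-2-hydroxy-N-methoxy-N,5-dimethylhex-4-enamide; 5 vinylmagnesium bromide
Product: 7 (4R)-4-hydroxy-7-methylocta-1,6-dien-3-one, via tetrahedral magnesium adduct 6 (not isolated)
Conditions: 5 (3 equiv), THF, −78 → 0 °C; inverse quench into cold 1 M HCl
Reagents that add atoms: none
Why: Weinreb ketone synthesis, in which the chelated tetrahedral adduct prevents over-addition and the cold acidic quench keeps the liberated amine from adding to the new vinyl ketone.

Step 4
Reactants: 8 4-methoxybenzyl alcohol; 9 2-chloro-N-methoxy-N-methylacetamide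
Product: 11 N-methoxy-2-[(4-methoxybenzyl)oxy]-N-methylacetamide, via sodium 4-methoxybenzyl oxide 10 (not isolated)
Conditions: NaH, THF, 0 °C; then 9, Bu4NI (cat.), 0 → 23 °C
Reagents that add atoms: none
Why: Williamson ether synthesis, an SN2 displacement of the activated α-chloro amide by the alkoxide, which should be much faster than attack on the Weinreb carbonyl.

Step 5
Reactants: 11 N-methoxy-2-[(4-methoxybenzyl)oxy]-N-methylacetamide; 12 isopropenylmagnesium bromide
Product: 14 1-[(4-methoxybenzyl)oxy]-3-methylbut-3-en-2-one, via tetrahedral magnesium adduct 13 (not isolated)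
Conditions: THF, −78 → 0 °C; cold 1 M HCl quench
Reagents that add atoms: none
Why: Weinreb ketone synthesis, which should give the isopropenyl ketone without over-addition.

Step 6
Reactants: 14 1-[(4-methoxybenzyl)oxy]-3-methylbut-3-en-2-one
Product: 15 tert-butyl({(1Z)-1-[(4-methoxybenzyl)oxy]-3-methylbuta-1,3-dien-2-yl}oxy)dimethylsilane
Conditions: TBSOTf, Et3N, CH2Cl2, −78 → 0 °C
Reagents that add atoms: tert-butyldimethylsilyl trifluoromethanesulfonate, CC(C)(C)[Si](C)(C)OS(=O)(=O)C(F)(F)F
Why: Soft enolisation and O-silylation at the only enolisable position (the CH2–OPMB carbon) should give the cross-conjugated silyl enol ether as the Z isomer, in which OPMB avoids allylic strain with the isopropenyl group and so sits on the outside of the s-cis diene.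

Step 7
Reactants: 7 (4R)-4-hydroxy-7-methylocta-1,6-dien-3-one; 15 tert-butyl({(1Z)-1-[(4-methoxybenzyl)oxy]-3-methylbuta-1,3-dien-2-yl}oxy)dimethylsilane
Product: 16 (2R)-1-[(1R,2R)-3-(tert-butyldimethylsilyloxy)-2-(4-methoxybenzyloxy)-4-methylcyclohex-3-en-1-yl]-2-hydroxy-5-methylhex-4-en-1-one
Conditions: 15 (1.3 equiv), PhMe (1 M), BHT (cat.), 0 → 23 °C, dark
Reagents that add atoms: none
Why: A normal-electron-demand, concerted but asynchronous Diels–Alder cycloaddition between the electron-rich diene 15 and the vinyl ketone of 7, whose carbonyl is activated and conformationally locked (s-cis enone, syn-planar O=C–C–O) by the internal O–H···O=C hydrogen bond; the closest known reaction type is the cycloaddition of oxygenated butadienes with α'-hydroxy vinyl ketones. The six-membered carbocycle is closed by suprafacial [4π+2π] addition in which the CH2 terminus of the diene bonds to the enone β-carbon and the CH–OPMB terminus to the α-carbon, so that ring bonds C5–C6 and C3–C4 of the target arise together. The ring carbon bearing the acyl group is set by the ketol stereocentre: in the hydrogen-bonded conformer the prenyl CH2 covers one face, and the 2-silyloxy group of the diene, which lies over this centre in the endo transition state, should force addition to the opposite (Si) face of the enone α-carbon. The neighbouring OPMB-bearing carbon is set by the endo rule together with the Z enol ether geometry, which should place OPMB and the acyl group cis. The step needs regioselectivity "ortho" to the 1-alkoxy group, secured by three factors that all direct the first bond to the CH2 terminus against the 2-silyloxy group: the stronger 1-donor (alkyl ether versus silyl ether), the 3-methyl group and the unsubstituted terminus; it also needs the endo and facial selectivity described above.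

Step 8
Reactants: 16 (2R)-1-[(1R,2R)-3-(tert-butyldimethylsilyloxy)-2-(4-methoxybenzyloxy)-4-methylcyclohex-3-en-1-yl]-2-hydroxy-5-methylhex-4-en-1-one
Product: 17 (2S)-1-[(1R,2R)-3-(tert-butyldimethylsilyloxy)-2-(4-methoxybenzyloxy)-4-methylcyclohex-3-en-1-yl]-5-methyl-1-oxohex-4-en-2-yl acetate
Conditions: PPh3, DIAD, AcOH, THF, 0 → 23 °C
Reagents that add atoms: acetic acid, CC(=O)O
Why: Mitsunobu reaction, in which acetate displaces the alkoxyphosphonium by SN2 with inversion at the carbinol carbon (activated by the adjacent ketone, no allylic pathway available), turning the (R)-alcohol into the (S)-acetate of the target.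

Step 9
Reactants: 17 (2S)-1-[(1R,2R)-3-(tert-butyldimethylsilyloxy)-2-(4-methoxybenzyloxy)-4-methylcyclohex-3-en-1-yl]-5-methyl-1-oxohex-4-en-2-yl acetate
Product: 18 (3S)-2-[(1S,2R)-3-(tert-butyldimethylsilyloxy)-2-(4-methoxybenzyloxy)-4-methylcyclohex-3-en-1-yl]-6-methylhepta-1,5-dien-3-yl acetate
Conditions: Tebbe reagent (1.2 equiv), pyridine (cat.), THF/PhMe, −40 → 0 °C; aq NaOH quench
Reagents that add atoms: Tebbe reagent Cp2Ti(μ-Cl)(μ-CH2)AlMe2, C[Al](C)C[Ti](Cl)(C1C=CC=C1)C1C=CC=C1
Why: Tebbe methylenation through the titanium methylidene is non-basic, so the two α-stereocentres and the β-alkoxy ketone are not endangered, and at low temperature the ketone should react much faster than the acetate while the silyl enol ether is inert.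

Step 10
Reactants: 18 (3S)-2-[(1S,2R)-3-(tert-butyldimethylsilyloxy)-2-(4-methoxybenzyloxy)-4-methylcyclohex-3-en-1-yl]-6-methylhepta-1,5-dien-3-yl acetate
Product: 19 (3S)-2-[(1S,2R)-2-(4-methoxybenzyloxy)-4-methyl-3-oxocyclohex-4-en-1-yl]-6-methylhepta-1,5-dien-3-yl acetate
Conditions: Pd(OAc)2 (1.1 equiv), MeCN, 23 → 40 °C
Reagents that add atoms: none
Why: Saegusa–Ito oxidation, in which palladation of the silyl enol ether at the methyl-bearing carbon and syn β-hydride elimination toward the ring CH2 should give the endocyclic 2-methylcyclohexenone; the 2-substituted allylic acetate is not prone to palladium-mediated 1,3-transposition.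

Step 11
Reactants: 19 (3S)-2-[(1S,2R)-2-(4-methoxybenzyloxy)-4-methyl-3-oxocyclohex-4-en-1-yl]-6-methylhepta-1,5-dien-3-yl acetate
Product: 20 (3S)-2-[(1S,2R,3S)-3-hydroxy-2-(4-methoxybenzyloxy)-4-methylcyclohex-4-en-1-yl]-6-methylhepta-1,5-dien-3-yl acetate
Conditions: NaBH4, CeCl3·7H2O, MeOH, −78 °C
Reagents that add atoms: none
Why: Luche 1,2-reduction; in the half-chair with the large side chain equatorial and the OPMB group axial, axial hydride delivery anti to the C–O bond should place the new hydroxyl (C2 of the target) cis to OPMB and to the side chain.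

Step 12
Reactants: 20 (3S)-2-[(1S,2R,3S)-3-hydroxy-2-(4-methoxybenzyloxy)-4-methylcyclohex-4-en-1-yl]-6-methylhepta-1,5-dien-3-yl acetate
Product: 21 (3S)-2-[(1R,2R,3R,4S,6S)-2-hydroxy-3-(4-methoxybenzyloxy)-1-methyl-7-oxabicyclo[4.1.0]heptan-4-yl]-6-methylhepta-1,5-dien-3-yl acetate
Conditions: VO(acac)2 (5 mol %), tBuOOH (decane), CH2Cl2, 0 → 23 °C
Reagents that add atoms: tert-butyl hydroperoxide, CC(C)(C)OO
Why: Hydroxyl-directed vanadium-catalysed epoxidation delivers oxygen to the ring alkene from the face of the allylic hydroxyl, setting C1 and C6 with the epoxide cis to that hydroxyl, while the two alkenes without a free allylic hydroxyl are not activated.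

Step 13
Reactants: 21 (3S)-2-[(1R,2R,3R,4S,6S)-2-hydroxy-3-(4-methoxybenzyloxy)-1-methyl-7-oxabicyclo[4.1.0]heptan-4-yl]-6-methylhepta-1,5-dien-3-yl acetate
Product: 22 (3S)-2-[(1R,2R,3R,4S,6S)-2,3-dihydroxy-1-methyl-7-oxabicyclo[4.1.0]heptan-4-yl]-6-methylhepta-1,5-dien-3-yl acetate
Conditions: DDQ, CH2Cl2/pH 7 buffer (10:1), 0 °C
Reagents that add atoms: none
Why: Oxidative cleavage of the 4-methoxybenzyl ether by DDQ (benzylic hydride abstraction, then hydrolysis of the oxocarbenium ion) leaves epoxide, acetate and alkenes untouched, and the excess water suppresses trapping by the neighbouring hydroxyl as an acetal.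

Step 14
Reactants: 22 (3S)-2-[(1R,2R,3R,4S,6S)-2,3-dihydroxy-1-methyl-7-oxabicyclo[4.1.0]heptan-4-yl]-6-methylhepta-1,5-dien-3-yl acetate
Product: 24 (1S,2R,3R,4S,6S)-4-[(3S)-3-acetoxy-6-methylhepta-1,5-dien-2-yl]-1-methyl-7-oxabicyclo[4.1.0]heptane-2,3-diyl bis[(2Z)-2-methylbut-2-enoate], via C3 monoangelate 23 (not isolated)
Conditions: angelic acid (6 equiv), 2,4,6-trichlorobenzoyl chloride, Et3N, PhMe, 23 °C; filter; then 22, 80 °C
Reagents that add atoms: angelic acid, C/C=C(/C)C(=O)O
Why: Yamaguchi-type acylation with the preformed mixed anhydride and no strongly nucleophilic catalyst should esterify both hindered secondary hydroxyls without Z to E isomerisation of the angeloyl group and without touching any stereocentre.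

Compound list
1 | methyl (2R)-oxirane-2-carboxylate (methyl (R)-glycidate) | COC(=O)[C@H]1CO1 | starting material
2 | (2-methylprop-1-en-1-yl)magnesium bromide | CC(C)=C[Mg]Br | starting material
3 | methyl (2R)-2-hydroxy-5-methylhex-4-enoate | COC(=O)[C@H](O)CC=C(C)C | intermediate
4 | (2R)-2-hydroxy-N-methoxy-N,5-dimethylhex-4-enamide | CON(C)C(=O)[C@H](O)CC=C(C)C | intermediate
5 | vinylmagnesium bromide | C=C[Mg]Br | starting material
6 | tetrahedral magnesium adduct of 4 and 5 (bis-bromomagnesium alkoxide) | C=CC(O[Mg]Br)(N(C)OC)[C@H](O[Mg]Br)CC=C(C)C | intermediate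
7 | (4R)-4-hydroxy-7-methylocta-1,6-dien-3-one | C=CC(=O)[C@H](O)CC=C(C)C | intermediate
8 | 4-methoxybenzyl alcohol | COc1ccc(CO)cc1 | starting material
9 | 2-chloro-N-methoxy-N-methylacetamide | CON(C)C(=O)CCl | starting material
10 | sodium 4-methoxybenzyl oxide | COc1ccc(C[O-])cc1.[Na+] | intermediate
11 | N-methoxy-2-[(4-methoxybenzyl)oxy]-N-methylacetamide | CON(C)C(=O)COCc1ccc(OC)cc1 | intermediate
12 | isopropenylmagnesium bromide | C=C(C)[Mg]Br | starting material
13 | tetrahedral magnesium adduct of 11 and 12 | C=C(C)C(O[Mg]Br)(N(C)OC)COCc1ccc(OC)cc1 | intermediate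
14 | 1-[(4-methoxybenzyl)oxy]-3-methylbut-3-en-2-one | C=C(C)C(=O)COCc1ccc(OC)cc1 | intermediate
15 | tert-butyl({(1Z)-1-[(4-methoxybenzyl)oxy]-3-methylbuta-1,3-dien-2-yl}oxy)dimethylsilane | C=C(C)/C(O[Si](C)(C)C(C)(C)C)=C/OCc1ccc(OC)cc1 | intermediate
16 | (2R)-1-[(1R,2R)-3-(tert-butyldimethylsilyloxy)-2-(4-methoxybenzyloxy)-4-methylcyclohex-3-en-1-yl]-2-hydroxy-5-methylhex-4-en-1-one (acyl and OPMB cis) | O=C([C@@H](CC=C(C)C)O)[C@@H]1CCC(C)=C(O[Si](C)(C)C(C)(C)C)[C@@H]1OCc2ccc(OC)cc2 | intermediate
17 | (2S)-1-[(1R,2R)-3-(tert-butyldimethylsilyloxy)-2-(4-methoxybenzyloxy)-4-methylcyclohex-3-en-1-yl]-5-methyl-1-oxohex-4-en-2-yl acetate | O=C([C@H](CC=C(C)C)OC(C)=O)[C@@H]1CCC(C)=C(O[Si](C)(C)C(C)(C)C)[C@@H]1OCc2ccc(OC)cc2 | intermediate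
18 | (3S)-2-[(1S,2R)-3-(tert-butyldimethylsilyloxy)-2-(4-methoxybenzyloxy)-4-methylcyclohex-3-en-1-yl]-6-methylhepta-1,5-dien-3-yl acetate | C=C([C@H](CC=C(C)C)OC(C)=O)[C@@H]1CCC(C)=C(O[Si](C)(C)C(C)(C)C)[C@@H]1OCc2ccc(OC)cc2 | intermediate
19 | (3S)-2-[(1S,2R)-2-(4-methoxybenzyloxy)-4-methyl-3-oxocyclohex-4-en-1-yl]-6-methylhepta-1,5-dien-3-yl acetate | C=C([C@H](CC=C(C)C)OC(C)=O)[C@@H]1CC=C(C)C(=O)[C@@H]1OCc2ccc(OC)cc2 | intermediate
20 | (3S)-2-[(1S,2R,3S)-3-hydroxy-2-(4-methoxybenzyloxy)-4-methylcyclohex-4-en-1-yl]-6-methylhepta-1,5-dien-3-yl acetate (all three ring substituents cis) | C=C([C@H](CC=C(C)C)OC(C)=O)[C@@H]1CC=C(C)[C@H](O)[C@@H]1OCc2ccc(OC)cc2 | intermediate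
21 | (3S)-2-[(1R,2R,3R,4S,6S)-2-hydroxy-3-(4-methoxybenzyloxy)-1-methyl-7-oxabicyclo[4.1.0]heptan-4-yl]-6-methylhepta-1,5-dien-3-yl acetate | C=C([C@H](CC=C(C)C)OC(C)=O)[C@@H]1C[C@@H]2O[C@]2(C)[C@H](O)[C@@H]1OCc3ccc(OC)cc3 | intermediate
22 | (3S)-2-[(1R,2R,3R,4S,6S)-2,3-dihydroxy-1-methyl-7-oxabicyclo[4.1.0]heptan-4-yl]-6-methylhepta-1,5-dien-3-yl acetate | C=C([C@H](CC=C(C)C)OC(C)=O)[C@@H]1C[C@@H]2O[C@]2(C)[C@H](O)[C@@H]1O | intermediate
23 | (1R,2R,3R,4S,6S)-4-[(3S)-3-acetoxy-6-methylhepta-1,5-dien-2-yl]-2-hydroxy-1-methyl-7-oxabicyclo[4.1.0]heptan-3-yl (2Z)-2-methylbut-2-enoate | C=C([C@H](CC=C(C)C)OC(C)=O)[C@@H]1C[C@@H]2O[C@]2(C)[C@H](O)[C@@H]1OC(=O)/C(C)=C\C | intermediate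
24 | (1S,2R,3R,4S,6S)-4-[(3S)-3-acetoxy-6-methylhepta-1,5-dien-2-yl]-1-methyl-7-oxabicyclo[4.1.0]heptane-2,3-diyl bis[(2Z)-2-methylbut-2-enoate] | C=C([C@H](CC=C(C)C)OC(C)=O)[C@@H]1C[C@@H]2O[C@]2(C)[C@H](OC(=O)/C(C)=C\C)[C@@H]1OC(=O)/C(C)=C\C | target

Total step count: 14 steps.
Longest linear sequence: 11 steps (steps 1–3, then 7–14; the diene branch, steps 4–6 then 7–14, is equally long).

Steps most likely to fail

Step 7. The prenyl CH2 is a small control group, so discrimination between the two enone faces may be insufficient, and some of the cycloaddition may leak to the regioisomer directed by the 2-silyloxy group. The fallback moves the control from the substrate to a catalyst. Setting out again from 7 and 15, the cycloaddition is run with a bidentate chiral Lewis acid, Cu(OTf)2 (divalent copper) with 2,2'-isopropylidenebis(4-tert-butyl-2-oxazoline), in CH2Cl2 at −40 °C. This binds the ketone and hydroxyl oxygens of 7 in a five-membered chelate (the same syn-planar arrangement). The ligand enantiomer is chosen to screen the Re face of the enone α-carbon, which is the matched pairing with the substrate; the stronger polarisation of the enone should also sharpen the regiochemical preference. No new compound is made (F0) and the route is rejoined at 16.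

Step 10. Palladation of the hindered, tetrasubstituted silyl enol ether may be slow, β-hydride loss may go toward the methyl group to give the exocyclic enone, or the allylic acetate may be ionised by the zerovalent palladium that is formed. The fallback replaces the palladium dehydrogenation by a selenium sequence. Setting out from 18, benzeneselenenyl chloride (1.0 equiv, CH2Cl2, −78 °C) converts the silyl enol ether regiospecifically into (3S)-2-[(1S,2R)-2-(4-methoxybenzyloxy)-4-methyl-3-oxo-4-(phenylselanyl)cyclohexyl]-6-methylhepta-1,5-dien-3-yl acetate F1. Oxidation (H2O2, pyridine, CH2Cl2, 0 °C) and syn elimination of the selenoxide should then give the enone, and the route is rejoined at 19.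

Step 14. The angeloyl group may isomerise from Z to E during activation, or the second acylation may stall at the hydroxyl flanked by the epoxide carbon. The fallback builds the angelate double bonds on the molecule instead of transferring them. Setting out from 22, both hydroxyls are esterified with 2-[bis(2,2,2-trifluoroethoxy)phosphoryl]propanoic acid (DIC, DMAP cat., CH2Cl2) to give (1S,2R,3R,4S,6S)-4-[(3S)-3-acetoxy-6-methylhepta-1,5-dien-2-yl]-1-methyl-7-oxabicyclo[4.1.0]heptane-2,3-diyl bis{2-[bis(2,2,2-trifluoroethoxy)phosphoryl]propanoate} F2. A double Still–Gennari olefination with acetaldehyde (KN(SiMe3)2, 18-crown-6, THF, −78 °C) should then form both (Z)-2-methylbut-2-enoates, and the route is rejoined at 24.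

Further compounds
F0 | step 7 | none | none
F1 | step 10 | (3S)-2-[(1S,2R)-2-(4-methoxybenzyloxy)-4-methyl-3-oxo-4-(phenylselanyl)cyclohexyl]-6-methylhepta-1,5-dien-3-yl acetate | C=C([C@H](CC=C(C)C)OC(C)=O)[C@@H]1CCC(C)([Se]c2ccccc2)C(=O)[C@@H]1OCc3ccc(OC)cc3
F2 | step 14 | (1S,2R,3R,4S,6S)-4-[(3S)-3-acetoxy-6-methylhepta-1,5-dien-2-yl]-1-methyl-7-oxabicyclo[4.1.0]heptane-2,3-diyl bis{2-[bis(2,2,2-trifluoroethoxy)phosphoryl]propanoate} | C=C([C@H](CC=C(C)C)OC(C)=O)[C@@H]1C[C@@H]2O[C@]2(C)[C@H](OC(=O)C(C)P(=O)(OCC(F)(F)F)OCC(F)(F)F)[C@@H]1OC(=O)C(C)P(=O)(OCC(F)(F)F)OCC(F)(F)F
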